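**Plan**

- Retrosynthesis (daucane locants: C1 quaternary methyl carbon, C2/C10 acetoxy carbons, C4 isopropyl carbinol, C5 ring-fusion CH, C6 aroyloxy carbon): remove the three esters, return O-6/H-5 to a C5=C6 alkene and C2/C10 to ketones, then cut C1–C5.
- Enabling feature: the C1–C5 bond alone divides a ten-membered carbocycle into the five- and the seven-membered ring, and C1 sits between the oxygenated C2 and C10 as the central carbon of a 2-methyl-1,3-diketone, so a ring alkyne C5≡C6 can accept its enol carbon across the ring.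
- The ten-membered enynedione is cut at C1–C2 (Reformatsky aldol, then oxidation), C6–C7 (alkyne–allyl chloride coupling) and C3–C4 (enolate allylation).
- Forward: a C2–C6 alkyne from (R)-2-hydroxy-3-methylbutanoic acid and a C7–C10 amide from 4-methylfuran-2(5H)-one are joined, SmI2 closes the ten-membered ring, gold then closes cyclopentane and cycloheptadiene together, and nine steps set oxidation levels and esters.
- Stereochemistry: C4 from the hydroxy acid by self-regeneration of the stereocentre; C1 from C4 in the transannular step; C2 and C6 by hydride delivery from the C4 hydroxyl (1,3-anti); C10 by chelation-controlled 1,3-syn reduction from O-2; C5 by hydrogen-atom transfer anti to the β-face groups after C4-hydroxyl-directed epoxidation.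

Key step: step 14

Remark: (R)-2-hydroxy-3-methylbutanoic acid is taken as commercial; Why lines use the daucane locants above (β = face of the angular methyl), names use azulene locants (C8a = C1, C1 = C2, C3 = C4, C3a = C5, C4 = C6, C8 = C10), and the carbonyl-flanked centres of 16–20 are carried as mixtures because they are erased later.

Step 1
Reactants: 1 (2R)-2-hydroxy-3-methylbutanoic acid; 2 2,2-dimethylpropanal
Product: 3 (2R,5R)-2-tert-butyl-5-(propan-2-yl)-1,3-dioxolan-4-one
Conditions: TsOH·H2O (cat.), H2SO4 (cat.), pentane, reflux, Dean–Stark; cis isomer purified by crystallisation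
Reagents that add atoms: none
Why: Acid-catalysed acetalisation with azeotropic water removal (Seebach dioxolanone) should give the cis acetal as the thermodynamic product, which fixes the acetal centre that relays the configuration in step 2.

Step 2
Reactants: 3 (2R,5R)-2-tert-butyl-5-(propan-2-yl)-1,3-dioxolan-4-one; 4 3-bromoprop-1-ene
Product: 5 (2R,5R)-2-tert-butyl-5-(propan-2-yl)-5-(prop-2-en-1-yl)-1,3-dioxolan-4-one
Conditions: LiN(i-Pr)2, THF, −78 °C; then 4, −78 → −20 °C
Reagents that add atoms: none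
Why: Self-regeneration of stereocentres: the lithium enolate is alkylated anti to the tert-butyl group, so allyl takes the place of the former hydrogen and the quaternary carbinol carbon (C4) is set with overall retention.

Step 3
Reactants: 5 (2R,5R)-2-tert-butyl-5-(propan-2-yl)-5-(prop-2-en-1-yl)-1,3-dioxolan-4-one
Product: 6 (2R,5R)-2-tert-butyl-5-(propan-2-yl)-5-(prop-2-en-1-yl)-1,3-dioxolan-4-ol (C4 epimers)
Conditions: i-Bu2AlH, CH2Cl2, −78 °C; Rochelle salt work-up
Reagents that add atoms: none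
Why: Low-temperature i-Bu2AlH reduction of a lactone stops at the aluminium hemiacetal, which gives the lactol on work-up; the new hemiacetal centre is of no consequence.

Step 4
Reactants: 6 (2R,5R)-2-tert-butyl-5-(propan-2-yl)-5-(prop-2-en-1-yl)-1,3-dioxolan-4-ol
Product: 8 (3R)-3-(propan-2-yl)hex-5-en-1-yn-3-ol, via hydroxy aldehyde 7 (not isolated)
Conditions: dimethyl (1-diazo-2-oxopropyl)phosphonate (2.5 equiv), K2CO3, MeOH, 0 °C → rt
Reagents that add atoms: dimethyl (1-diazo-2-oxopropyl)phosphonate, COP(=O)(OC)C(=[N+]=[N-])C(C)=O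
Why: Ohira–Bestmann (Seyferth–Gilbert) homologation: methanolic carbonate opens the hemiacetal to the non-enolisable α-hydroxy aldehyde with loss of pivalaldehyde, and the diazomethylphosphonate formed in situ converts it into the terminal alkyne without touching the quaternary centre.

Step 5
Reactants: 8 (3R)-3-(propan-2-yl)hex-5-en-1-yn-3-ol
Product: 9 triethyl{[(3R)-3-(propan-2-yl)hex-5-en-1-yn-3-yl]oxy}silane
Conditions: Et3SiOTf, 2,6-lutidine, CH2Cl2, −78 → 0 °C
Reagents that add atoms: triethylsilyl trifluoromethanesulfonate, CC[Si](CC)(CC)OS(=O)(=O)C(F)(F)F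
Why: A silyl triflate with a hindered base silylates tertiary propargylic alcohols; the ether guards the carbinol against Meyer–Schuster ionisation and retro-aldol cleavage later on.

Step 6
Reactants: 10 4-methylfuran-2(5H)-one
Product: 11 (2Z)-4-hydroxy-N-methoxy-N,3-dimethylbut-2-enamide
Conditions: MeNH(OMe)·HCl, AlMe3, CH2Cl2, 0 °C → rt
Reagents that add atoms: N,O-dimethylhydroxylamine hydrochloride, CNOC.Cl
Why: Weinreb aminolysis of a lactone by the aluminium amide opens the butenolide at the acyl carbon, so the ring-derived (Z) geometry of the alkene is carried into the open chain.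

Step 7
Reactants: 11 (2Z)-4-hydroxy-N-methoxy-N,3-dimethylbut-2-enamide
Product: 12 (2Z)-4-chloro-N-methoxy-N,3-dimethylbut-2-enamide
Conditions: NCS, Me2S, CH2Cl2, −20 → 0 °C
Reagents that add atoms: N-chlorosuccinimide, O=C1CCC(=O)N1Cl
Why: Corey–Kim chlorination replaces the primary allylic hydroxyl by SN2 attack of chloride on the alkoxysulfonium ion under neutral conditions, so neither allylic transposition nor Z to E isomerisation is expected.

Step 8
Reactants: 9 triethyl{[(3R)-3-(propan-2-yl)hex-5-en-1-yn-3-yl]oxy}silane; 12 (2Z)-4-chloro-N-methoxy-N,3-dimethylbut-2-enamide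
Product: 13 (2Z,7R)-N-methoxy-N,3-dimethyl-7-(propan-2-yl)-7-[(triethylsilyl)oxy]deca-2,9-dien-5-ynamide
Conditions: CuI, NaI, K2CO3, DMF, rt
Reagents that add atoms: none
Why: Copper-mediated coupling of a terminal alkyne with a primary allylic halide (in situ Finkelstein activation) forms the C6–C7 bond by SN2 substitution under a carbonate base that should leave the skipped enyne unisomerised.

Step 9
Reactants: 13 (2Z,7R)-N-methoxy-N,3-dimethyl-7-(propan-2-yl)-7-[(triethylsilyl)oxy]deca-2,9-dien-5-ynamide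
Product: 14 (4Z,9R)-5-methyl-9-(propan-2-yl)-9-[(triethylsilyl)oxy]dodeca-4,11-dien-7-yn-3-one
Conditions: EtMgBr, THF, −78 → 0 °C; aqueous work-up
Reagents that add atoms: ethylmagnesium bromide, CC[Mg]Br
Why: Weinreb ketone synthesis: the chelated tetrahedral magnesium adduct prevents over-addition and the β,β-disubstituted enamide takes the Grignard reagent 1,2.

Step 10
Reactants: 14 (4Z,9R)-5-methyl-9-(propan-2-yl)-9-[(triethylsilyl)oxy]dodeca-4,11-dien-7-yn-3-one
Product: 16 (4Z,9R)-2-bromo-5-methyl-9-(propan-2-yl)-9-[(triethylsilyl)oxy]dodeca-4,11-dien-7-yn-3-one (C2 epimers), via trimethylsilyl dienol ether 15 (not isolated)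
Conditions: LiN(SiMe3)2, Me3SiCl, THF, −78 °C; then NBS, −78 → −20 °C
Reagents that add atoms: N-bromosuccinimide, O=C1CCC(=O)N1Br; chlorotrimethylsilane, C[Si](C)(C)Cl (its silicon stays only in 15)
Why: Kinetic α′-deprotonation of the enone with in situ silyl trapping gives the 2-silyloxy diene, which NBS brominates at its terminal enol carbon (C1); the bromide-bearing centre forms as a mixture and is erased in step 12.

Step 11
Reactants: 16 (4Z,9R)-2-bromo-5-methyl-9-(propan-2-yl)-9-[(triethylsilyl)oxy]dodeca-4,11-dien-7-yn-3-one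
Product: 18 (3R,8Z)-10-bromo-7-methyl-9-oxo-3-(propan-2-yl)-3-[(triethylsilyl)oxy]undec-7-en-4-ynal (C10 epimers), via vicinal diol 17 (not isolated)
Conditions: OsO4 (2 mol %), NaIO4, 2,6-lutidine, dioxane/H2O 3:1, rt
Reagents that add atoms: sodium periodate, [Na+].[O-]I(=O)(=O)=O (oxygen relayed through OsO4)
Why: Lemieux–Johnson cleavage: OsO4 dihydroxylates the electron-rich monosubstituted vinyl group in preference to the conjugated trisubstituted enone alkene and the alkyne, and periodate cleaves the diol to the C2 aldehyde.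

Step 12
Reactants: 18 (3R,8Z)-10-bromo-7-methyl-9-oxo-3-(propan-2-yl)-3-[(triethylsilyl)oxy]undec-7-en-4-ynal
Product: 19 (2Z,7R)-9-hydroxy-3,10-dimethyl-7-(propan-2-yl)-7-[(triethylsilyl)oxy]cyclodec-2-en-5-yn-1-one (C9/C10 diastereomers)
Conditions: SmI2 (2.2 equiv), THF, −78 °C, slow addition of 18 (final 0.003 M); aqueous work-up
Reagents that add atoms: none
Why: Intramolecular samarium Reformatsky reaction: SmI2 reduces the C–Br bond to a trivalent samarium enolate that is held on the aldehyde through the metal, the established way to close eight- to fourteen-membered rings at high dilution; the two new centres are removed in step 13.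

Step 13
Reactants: 19 (2Z,7R)-9-hydroxy-3,10-dimethyl-7-(propan-2-yl)-7-[(triethylsilyl)oxy]cyclodec-2-en-5-yn-1-one
Product: 20 (4Z,9R)-2,5-dimethyl-9-(propan-2-yl)-9-[(triethylsilyl)oxy]cyclodec-4-en-7-yne-1,3-dione (C2 epimers/enol)
Conditions: Dess–Martin periodinane, CH2Cl2, 0 °C → rt
Reagents that add atoms: none
Why: Dess–Martin oxidation of the β-hydroxy ketone gives the 2-methyl-1,3-diketone under neutral conditions that neither eliminate the β-silyloxy group nor move the skipped alkene.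

Step 14
Reactants: 20 (4Z,9R)-2,5-dimethyl-9-(propan-2-yl)-9-[(triethylsilyl)oxy]cyclodec-4-en-7-yne-1,3-dione
Product: 21 (3R,8aR)-6,8a-dimethyl-3-(propan-2-yl)-3-[(triethylsilyl)oxy]-2,3,5,8a-tetrahydroazulene-1,8-dione
Conditions: (t-Bu)2(2-biphenylyl)PAuNTf2 (5 mol %), CH2Cl2 (0.005 M), 23 °C
Reagents that add atoms: none
Why: Proposed new method: cationic monovalent gold coordinates the ring alkyne on its outer face, the dienol formed by enolisation of C1–H toward the enone carbonyl attacks C5 from inside the ring anti to gold, and the enol proton protodeaurates the C6 vinyl-gold to leave the cis C5=C6 alkene. The closest known reaction is the intramolecular gold-catalysed Conia-ene 5-exo-dig carbocyclisation of β-dicarbonyl compounds onto alkynes, not yet run across a ten-membered ring. The C1–C5 bond closes the cyclopentanone as a 5-(enolexo)-exo-dig process through C2–C3–C4 and, being the same bond, the cycloheptadienone as a 7-(enolendo)-endo-dig process through C10–C9=C8–C7–C6. The new quaternary centre C1 is controlled by C4: in the forming cyclopentane the C1 methyl should take the face of the silyloxy group and avoid a syn-pentane contact with the isopropyl group. The step needs C-attack at C5 rather than at C6 (6/6 closure) or O-attack; it relies on the three-atom tether with its fully substituted C4, on the bulky phosphine that keeps gold on the less hindered C6, and on the strain of the bridged enol ethers that O-attack would give.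

Step 15
Reactants: 21 (3R,8aR)-6,8a-dimethyl-3-(propan-2-yl)-3-[(triethylsilyl)oxy]-2,3,5,8a-tetrahydroazulene-1,8-dione
Product: 22 (3R,8aR)-3-hydroxy-6,8a-dimethyl-3-(propan-2-yl)-2,3,5,8a-tetrahydroazulene-1,8-dione
Conditions: HF·pyridine, pyridine, THF, 0 °C → rt
Reagents that add atoms: none
Why: Buffered fluoride cleaves the tertiary silyl ether without the basic conditions that would open the β-hydroxy cyclopentanone by retro-aldol reaction.

Step 16
Reactants: 22 (3R,8aR)-3-hydroxy-6,8a-dimethyl-3-(propan-2-yl)-2,3,5,8a-tetrahydroazulene-1,8-dione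
Product: 23 (1S,3R,8aR)-1,3-dihydroxy-6,8a-dimethyl-3-(propan-2-yl)-1,2,3,8a-tetrahydroazulen-8(5H)-one
Conditions: Me4NBH(OAc)3 (1.5 equiv), MeCN/AcOH 1:1, −35 °C
Reagents that add atoms: none
Why: Evans–Saksena reduction: the C4 hydroxyl exchanges onto boron and delivers hydride intramolecularly to the β-face of the C2 ketone, giving the 1,3-anti (2α) alcohol, while the conjugated neopentyl enone should survive limited reagent at low temperature.

Step 17
Reactants: 23 (1S,3R,8aR)-1,3-dihydroxy-6,8a-dimethyl-3-(propan-2-yl)-1,2,3,8a-tetrahydroazulen-8(5H)-one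
Product: 25 (1S,3R,8R,8aR)-6,8a-dimethyl-3-(propan-2-yl)-1,2,3,5,8,8a-hexahydroazulene-1,3,8-triol, via diethylboron chelate 24 (not isolated)
Conditions: Et2BOMe, THF/MeOH 4:1, −78 °C; NaBH4, −78 °C; AcOH quench; repeated evaporation from MeOH
Reagents that add atoms: none
Why: Narasaka–Prasad reduction: the O-2/C10-carbonyl diethylboron chelate is attacked by external borohydride axially, on the side of H-2 and anti to the pseudo-axial C5 substituent of the chelate ring, which should give the 1,3-syn (10α) allylic alcohol by 1,2-reduction.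

Step 18
Reactants: 25 (1S,3R,8R,8aR)-6,8a-dimethyl-3-(propan-2-yl)-1,2,3,5,8,8a-hexahydroazulene-1,3,8-triol
Product: 26 (1S,3R,8R,8aR)-3-hydroxy-6,8a-dimethyl-3-(propan-2-yl)-1,2,3,5,8,8a-hexahydroazulene-1,8-diyl diacetate
Conditions: Ac2O, pyridine, DMAP (cat.), CH2Cl2, 0 °C → rt
Reagents that add atoms: acetic anhydride, CC(=O)OC(C)=O
Why: DMAP-catalysed acetylation esterifies the two secondary hydroxyls and leaves the hindered tertiary carbinol free.

Step 19
Reactants: 26 (1S,3R,8R,8aR)-3-hydroxy-6,8a-dimethyl-3-(propan-2-yl)-1,2,3,5,8,8a-hexahydroazulene-1,8-diyl diacetate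
Product: 27 (1S,3R,3aS,4R,8R,8aR)-3a,4-epoxy-3-hydroxy-6,8a-dimethyl-3-(propan-2-yl)-1,2,3,3a,4,5,8,8a-octahydroazulene-1,8-diyl diacetate
Conditions: VO(acac)2 (5 mol %), t-BuOOH, CH2Cl2, 0 °C → rt
Reagents that add atoms: tert-butyl hydroperoxide, CC(C)(C)OO
Why: Vanadium-catalysed hydroxyl-directed epoxidation: the tertiary allylic C4 hydroxyl binds the vanadium peroxide and delivers oxygen to its own (β) face of the C5=C6 alkene only, the other alkene having no free allylic hydroxyl.

Step 20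
Reactants: 27 (1S,3R,3aS,4R,8R,8aR)-3a,4-epoxy-3-hydroxy-6,8a-dimethyl-3-(propan-2-yl)-1,2,3,3a,4,5,8,8a-octahydroazulene-1,8-diyl diacetate
Product: 28 (1S,3R,3aS,4R,8R,8aR)-3,4-dihydroxy-6,8a-dimethyl-3-(propan-2-yl)-1,2,3,3a,4,5,8,8a-octahydroazulene-1,8-diyl diacetate
Conditions: Cp2TiCl2 (20 mol %), Mn dust, 2,4,6-collidine·HCl, 1,4-cyclohexadiene, THF, rt
Reagents that add atoms: none
Why: Nugent–RajanBabu/Gansäuer reductive epoxide opening: trivalent titanium (Cp2TiCl) cleaves the C5–O bond to the tertiary radical, and hydrogen-atom transfer from 1,4-cyclohexadiene should occur on the α-face, anti to the angular methyl, the C4 oxygen and the titanium alkoxide at C6, setting the trans ring fusion.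

Step 21
Reactants: 28 (1S,3R,3aS,4R,8R,8aR)-3,4-dihydroxy-6,8a-dimethyl-3-(propan-2-yl)-1,2,3,3a,4,5,8,8a-octahydroazulene-1,8-diyl diacetate
Product: 29 (1S,3R,3aR,8R,8aR)-3-hydroxy-6,8a-dimethyl-4-oxo-3-(propan-2-yl)-1,2,3,3a,4,5,8,8a-octahydroazulene-1,8-diyl diacetate
Conditions: Dess–Martin periodinane, CH2Cl2, 0 °C
Reagents that add atoms: none
Why: Dess–Martin oxidation of the only secondary alcohol under neutral conditions should spare C5 from epimerisation and the β,γ-alkene from conjugation.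

Step 22
Reactants: 29 (1S,3R,3aR,8R,8aR)-3-hydroxy-6,8a-dimethyl-4-oxo-3-(propan-2-yl)-1,2,3,3a,4,5,8,8a-octahydroazulene-1,8-diyl diacetate
Product: 30 (1S,3R,3aS,4S,8R,8aR)-3,4-dihydroxy-6,8a-dimethyl-3-(propan-2-yl)-1,2,3,3a,4,5,8,8a-octahydroazulene-1,8-diyl diacetate
Conditions: Me4NBH(OAc)3, MeCN/AcOH 1:1, −30 °C
Reagents that add atoms: none
Why: Evans–Saksena reduction again: hydride is delivered from the boron-bound C4 hydroxyl across the β-face of the β-hydroxy ketone, which inverts C6 to the 1,3-anti (6α) alcohol.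

Step 23
Reactants: 30 (1S,3R,3aS,4S,8R,8aR)-3,4-dihydroxy-6,8a-dimethyl-3-(propan-2-yl)-1,2,3,3a,4,5,8,8a-octahydroazulene-1,8-diyl diacetate; 31 3,4-dimethoxybenzoyl chloride
Product: 32 (1S,3R,3aS,4S,8R,8aR)-1,8-bis(acetyloxy)-3-hydroxy-6,8a-dimethyl-3-(propan-2-yl)-1,2,3,3a,4,5,8,8a-octahydroazulen-4-yl 3,4-dimethoxybenzoate
Conditions: Et3N, DMAP, CH2Cl2, rt
Reagents that add atoms: none
Why: DMAP-catalysed acylation of the only secondary hydroxyl with the aroyl chloride; the tertiary C4 hydroxyl does not react.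

**Compound list**

1 | (2R)-2-hydroxy-3-methylbutanoic acid | CC(C)[C@@H](O)C(=O)O | starting material
2 | 2,2-dimethylpropanal | CC(C)(C)C=O | starting material
3 | (2R,5R)-2-tert-butyl-5-(propan-2-yl)-1,3-dioxolan-4-one | CC(C)[C@H]1O[C@@H](C(C)(C)C)OC1=O | intermediate
4 | 3-bromoprop-1-ene | C=CCBr | starting material
5 | (2R,5R)-2-tert-butyl-5-(propan-2-yl)-5-(prop-2-en-1-yl)-1,3-dioxolan-4-one | C=CC[C@]1(C(C)C)O[C@@H](C(C)(C)C)OC1=O | intermediate
6 | (2R,5R)-2-tert-butyl-5-(propan-2-yl)-5-(prop-2-en-1-yl)-1,3-dioxolan-4-ol (C4 epimers) | C=CC[C@]1(C(C)C)O[C@@H](C(C)(C)C)OC1O | intermediate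
7 | (2R)-2-hydroxy-2-(propan-2-yl)pent-4-enal | C=CC[C@@](O)(C(C)C)C=O | intermediate (not isolated)
8 | (3R)-3-(propan-2-yl)hex-5-en-1-yn-3-ol | C=CC[C@@](O)(C(C)C)C#C | intermediate
9 | triethyl{[(3R)-3-(propan-2-yl)hex-5-en-1-yn-3-yl]oxy}silane | C=CC[C@@](O[Si](CC)(CC)CC)(C(C)C)C#C | intermediate
10 | 4-methylfuran-2(5H)-one | CC1=CC(=O)OC1 | starting material
11 | (2Z)-4-hydroxy-N-methoxy-N,3-dimethylbut-2-enamide | OC/C(C)=C\C(=O)N(C)OC | intermediate
12 | (2Z)-4-chloro-N-methoxy-N,3-dimethylbut-2-enamide | ClC/C(C)=C\C(=O)N(C)OC | intermediate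
13 | (2Z,7R)-N-methoxy-N,3-dimethyl-7-(propan-2-yl)-7-[(triethylsilyl)oxy]deca-2,9-dien-5-ynamide | C=CC[C@@](O[Si](CC)(CC)CC)(C(C)C)C#CC/C(C)=C\C(=O)N(C)OC | intermediate
14 | (4Z,9R)-5-methyl-9-(propan-2-yl)-9-[(triethylsilyl)oxy]dodeca-4,11-dien-7-yn-3-one | C=CC[C@@](O[Si](CC)(CC)CC)(C(C)C)C#CC/C(C)=C\C(=O)CC | intermediate
15 | {[(4Z,9R)-5-methyl-9-(propan-2-yl)-9-[(triethylsilyl)oxy]dodeca-2,4,11-trien-7-yn-3-yl]oxy}trimethylsilane (C2=C3 geometry not defined) | C=CC[C@@](O[Si](CC)(CC)CC)(C(C)C)C#CC/C(C)=C\C(O[Si](C)(C)C)=CC | intermediate (not isolated)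
16 | (4Z,9R)-2-bromo-5-methyl-9-(propan-2-yl)-9-[(triethylsilyl)oxy]dodeca-4,11-dien-7-yn-3-one (C2 epimers) | C=CC[C@@](O[Si](CC)(CC)CC)(C(C)C)C#CC/C(C)=C\C(=O)C(C)Br | intermediate
17 | (4Z,9R)-2-bromo-11,12-dihydroxy-5-methyl-9-(propan-2-yl)-9-[(triethylsilyl)oxy]dodec-4-en-7-yn-3-one (C2/C11 epimers) | OCC(O)C[C@@](O[Si](CC)(CC)CC)(C(C)C)C#CC/C(C)=C\C(=O)C(C)Br | intermediate (not isolated)
18 | (3R,8Z)-10-bromo-7-methyl-9-oxo-3-(propan-2-yl)-3-[(triethylsilyl)oxy]undec-7-en-4-ynal (C10 epimers) | O=CC[C@@](O[Si](CC)(CC)CC)(C(C)C)C#CC/C(C)=C\C(=O)C(C)Br | intermediate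
19 | (2Z,7R)-9-hydroxy-3,10-dimethyl-7-(propan-2-yl)-7-[(triethylsilyl)oxy]cyclodec-2-en-5-yn-1-one (C9/C10 diastereomers) | CC1C(O)C[C@@](O[Si](CC)(CC)CC)(C(C)C)C#CC/C(C)=C\C1=O | intermediate
20 | (4Z,9R)-2,5-dimethyl-9-(propan-2-yl)-9-[(triethylsilyl)oxy]cyclodec-4-en-7-yne-1,3-dione (C2 epimers/enol) | CC1C(=O)C[C@@](O[Si](CC)(CC)CC)(C(C)C)C#CC/C(C)=C\C1=O | intermediate
21 | (3R,8aR)-6,8a-dimethyl-3-(propan-2-yl)-3-[(triethylsilyl)oxy]-2,3,5,8a-tetrahydroazulene-1,8-dione | C1C(C)=CC(=O)[C@@]2(C)C(=O)C[C@@](O[Si](CC)(CC)CC)(C(C)C)C2=C1 | intermediate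
22 | (3R,8aR)-3-hydroxy-6,8a-dimethyl-3-(propan-2-yl)-2,3,5,8a-tetrahydroazulene-1,8-dione | C1C(C)=CC(=O)[C@@]2(C)C(=O)C[C@@](O)(C(C)C)C2=C1 | intermediate
23 | (1S,3R,8aR)-1,3-dihydroxy-6,8a-dimethyl-3-(propan-2-yl)-1,2,3,8a-tetrahydroazulen-8(5H)-one | C1C(C)=CC(=O)[C@@]2(C)[C@@H](O)C[C@@](O)(C(C)C)C2=C1 | intermediate
24 | (1S,3R,8aR)-1-[(diethylboranyl)oxy]-3-hydroxy-6,8a-dimethyl-3-(propan-2-yl)-1,2,3,8a-tetrahydroazulen-8(5H)-one (boron chelated to the C8 carbonyl) | C1C(C)=CC(=O)[C@@]2(C)[C@@H](OB(CC)CC)C[C@@](O)(C(C)C)C2=C1 | intermediate (not isolated)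
25 | (1S,3R,8R,8aR)-6,8a-dimethyl-3-(propan-2-yl)-1,2,3,5,8,8a-hexahydroazulene-1,3,8-triol | C1C(C)=C[C@@H](O)[C@@]2(C)[C@@H](O)C[C@@](O)(C(C)C)C2=C1 | intermediate
26 | (1S,3R,8R,8aR)-3-hydroxy-6,8a-dimethyl-3-(propan-2-yl)-1,2,3,5,8,8a-hexahydroazulene-1,8-diyl diacetate | C1C(C)=C[C@@H](OC(C)=O)[C@@]2(C)[C@@H](OC(C)=O)C[C@@](O)(C(C)C)C2=C1 | intermediate
27 | (1S,3R,3aS,4R,8R,8aR)-3a,4-epoxy-3-hydroxy-6,8a-dimethyl-3-(propan-2-yl)-1,2,3,3a,4,5,8,8a-octahydroazulene-1,8-diyl diacetate | C1C(C)=C[C@@H](OC(C)=O)[C@@]2(C)[C@@H](OC(C)=O)C[C@@](O)(C(C)C)[C@]23O[C@@H]31 | intermediate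
28 | (1S,3R,3aS,4R,8R,8aR)-3,4-dihydroxy-6,8a-dimethyl-3-(propan-2-yl)-1,2,3,3a,4,5,8,8a-octahydroazulene-1,8-diyl diacetate | O[C@@H]1CC(C)=C[C@@H](OC(C)=O)[C@@]2(C)[C@@H](OC(C)=O)C[C@@](O)(C(C)C)[C@H]12 | intermediate
29 | (1S,3R,3aR,8R,8aR)-3-hydroxy-6,8a-dimethyl-4-oxo-3-(propan-2-yl)-1,2,3,3a,4,5,8,8a-octahydroazulene-1,8-diyl diacetate | O=C1CC(C)=C[C@@H](OC(C)=O)[C@@]2(C)[C@@H](OC(C)=O)C[C@@](O)(C(C)C)[C@H]12 | intermediate
30 | (1S,3R,3aS,4S,8R,8aR)-3,4-dihydroxy-6,8a-dimethyl-3-(propan-2-yl)-1,2,3,3a,4,5,8,8a-octahydroazulene-1,8-diyl diacetate | O[C@H]1CC(C)=C[C@@H](OC(C)=O)[C@@]2(C)[C@@H](OC(C)=O)C[C@@](O)(C(C)C)[C@H]12 | intermediate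
31 | 3,4-dimethoxybenzoyl chloride | COc1ccc(C(Cl)=O)cc1OC | starting material
32 | (1S,3R,3aS,4S,8R,8aR)-1,8-bis(acetyloxy)-3-hydroxy-6,8a-dimethyl-3-(propan-2-yl)-1,2,3,3a,4,5,8,8a-octahydroazulen-4-yl 3,4-dimethoxybenzoate | COc1ccc(C(=O)O[C@H]2CC(C)=C[C@@H](OC(C)=O)[C@@]3(C)[C@@H](OC(C)=O)C[C@@](O)(C(C)C)[C@H]23)cc1OC | target

**Count and risks**

Total steps: 23. Longest linear sequence: 21 steps (steps 1–5, then 8–23).

1. Step 14 (proposed new method). The enol may add to the distal alkyne carbon C6 (6-endo closure to a 6/6 bicycle), a carbonyl oxygen may add in place of carbon, or the ring may fail to reach a reactive conformation before the catalyst is lost. Fallback: setting out from 20, an oxidative free-radical cyclisation with Mn(OAc)3·2H2O in ethanol (Snider-type) replaces π-acid activation. Trivalent manganese oxidises the 2-methyl-1,3-diketone to its C1 radical, which can react only at carbon and prefers 5-exo-dig addition to C5. The resulting vinyl radical takes a hydrogen atom from ethanol, and the route is rejoined at 21.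

2. Step 17. Hydride may still arrive on the face anti to the angular methyl despite the chelate (intrinsic bias of the ring), leading to the C10 epimer, or may add 1,4. Fallback, reagent control in place of chelation control: setting out from 23, the secondary hydroxyl alone is acetylated (Ac2O, pyridine, 0 °C) to (1S,3R,8aR)-3-hydroxy-6,8a-dimethyl-8-oxo-3-(propan-2-yl)-1,2,3,5,8,8a-hexahydroazulen-1-yl acetate F1. The enone is then reduced with (S)-2-methyl-CBS-oxazaborolidine and catecholborane at −78 °C; the Corey model, with the quaternary carbon as the large group, predicts (1S,3R,8R,8aS)-3,8-dihydroxy-6,8a-dimethyl-3-(propan-2-yl)-1,2,3,5,8,8a-hexahydroazulen-1-yl acetate F2. Acetylation (Ac2O, DMAP) rejoins the route at 26.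

3. Step 20. Hydrogen-atom transfer may take place on the β-face (cis ring fusion), or a second titanium may deoxygenate the epoxide back to the alkene. Fallback, thermodynamic in place of kinetic control of C5: setting out from 27, the cis-fused product of such a reduction, (1S,3R,3aR,4R,8R,8aR)-3,4-dihydroxy-6,8a-dimethyl-3-(propan-2-yl)-1,2,3,3a,4,5,8,8a-octahydroazulene-1,8-diyl diacetate F3, is oxidised with Dess–Martin periodinane. In the resulting (1S,3R,3aS,8R,8aR)-3-hydroxy-6,8a-dimethyl-4-oxo-3-(propan-2-yl)-1,2,3,3a,4,5,8,8a-octahydroazulene-1,8-diyl diacetate F4 the fusion carbon is α to the ketone. DBU in toluene should equilibrate it to the trans-fused ketone, in which C6 lies next to the C4 hydroxyl (hydrogen bond) and away from the isopropyl group, and the route is rejoined at 29.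

**Further compounds**

F0 | step 14 | none | none
F1 | step 17 | (1S,3R,8aR)-3-hydroxy-6,8a-dimethyl-8-oxo-3-(propan-2-yl)-1,2,3,5,8,8a-hexahydroazulen-1-yl acetate | C1C(C)=CC(=O)[C@@]2(C)[C@@H](OC(C)=O)C[C@@](O)(C(C)C)C2=C1
F2 | step 17 | (1S,3R,8R,8aS)-3,8-dihydroxy-6,8a-dimethyl-3-(propan-2-yl)-1,2,3,5,8,8a-hexahydroazulen-1-yl acetate | C1C(C)=C[C@@H](O)[C@@]2(C)[C@@H](OC(C)=O)C[C@@](O)(C(C)C)C2=C1
F3 | step 20 | (1S,3R,3aR,4R,8R,8aR)-3,4-dihydroxy-6,8a-dimethyl-3-(propan-2-yl)-1,2,3,3a,4,5,8,8a-octahydroazulene-1,8-diyl diacetate | O[C@@H]1CC(C)=C[C@@H](OC(C)=O)[C@@]2(C)[C@@H](OC(C)=O)C[C@@](O)(C(C)C)[C@@H]12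
F4 | step 20 | (1S,3R,3aS,8R,8aR)-3-hydroxy-6,8a-dimethyl-4-oxo-3-(propan-2-yl)-1,2,3,3a,4,5,8,8a-octahydroazulene-1,8-diyl diacetate | O=C1CC(C)=C[C@@H](OC(C)=O)[C@@]2(C)[C@@H](OC(C)=O)C[C@@](O)(C(C)C)[C@@H]12
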